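**Retrosynthetic overview**
1. Target ⇐ E-selective cross-metathesis of 1β-acryloyloxypolygodial with 4-vinylphenol; the arene is added last, so the phenol never needs protection.
2. Dialdehyde ⇐ double Swern oxidation of the 11,12-diol ⇐ allylic hydroxylation (C12) of 1β-acryloyloxydrimenol.
3. Both rings ⇐ one proton-initiated head-to-tail cation–olefin bicyclisation of (8R)-8-acryloyloxy-(2E,6E)-farnesol: ring A closes first (C4–C5 bond), then ring B (C9–C10 bond). The C8 ester stereocentre (future C1) is carried through the cascade and is expected to set C5, C9 and C10.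
4. (8R)-8-Hydroxyfarnesyl acetate ⇐ asymmetric allylboration plus cross-metathesis prenylation of 8-oxogeranyl acetate ⇐ SeO2 oxidation of geranyl acetate.

Assumption: the SMILES is read as 1β-(E)-p-coumaroyloxypolygodial, (1R,5S,9R,10S) in drimane numbering; α/β descriptors below refer to that numbering (10-CH3 = β).

**Step 1**
Reactants: 1 geranyl acetate
Product: 3 (2E,6E)-3,7-dimethyl-8-oxoocta-2,6-dien-1-yl acetate, via (2E,6E)-8-hydroxygeranyl acetate 2 (not isolated)
Conditions: SeO2 (1.2 equiv), wet 1,4-dioxane, 80 °C, 4 h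
Reagents that add atoms: selenium dioxide, O=[Se]=O
Why: Riley allylic oxidation (ene reaction then [2,3]-sigmatropic shift) attacks the E-methyl of the acetate-remote, more electron-rich trisubstituted alkene, and the E-allylic alcohol 2 is oxidised on to the E-enal, which fixes the 6E geometry.

**Step 2**
Reactants: 3 (2E,6E)-3,7-dimethyl-8-oxoocta-2,6-dien-1-yl acetate; 4 B-allyldiisopinocampheylborane of the (−)-α-pinene series (lIpc2B(allyl))
Product: 6 (2E,6E,8R)-8-hydroxy-3,7-dimethylundeca-2,6,10-trien-1-yl acetate, via diisopinocampheylborinate ester 5 (not isolated)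
Conditions: 4 (1.3 equiv, 1 M in pentane), Et2O, −78 °C, 2 h; then ethanolamine (1.5 equiv), rt, filter
Reagents that add atoms: B-allyldiisopinocampheylborane (4), C=CCB([C@H]1C[C@H]2C[C@@H]([C@@H]1C)C2(C)C)[C@H]1C[C@H]2C[C@@H]([C@@H]1C)C2(C)C
Why: Brown asymmetric allylboration through a closed chair transition state gives reagent-controlled addition to one enal face (the reagent sense that turns benzaldehyde into (R)-1-phenylbut-3-en-1-ol, typically ≥90% ee), which sets the 8R carbinol, while the acetate is inert at −78 °C and survives the non-oxidative ethanolamine work-up.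

**Step 3**
Reactants: 6 (2E,6E,8R)-8-hydroxy-3,7-dimethylundeca-2,6,10-trien-1-yl acetate; 7 2-methyl-2-butene
Product: 8 (2E,6E,8R)-8-hydroxy-3,7,11-trimethyldodeca-2,6,10-trien-1-yl acetate [(8R)-8-hydroxyfarnesyl acetate]
Conditions: 7 (large excess, co-solvent), second-generation Grubbs catalyst RuCl2(=CHPh)(H2IMes)(PCy3) (5 mol %), CH2Cl2, 35 °C, sealed vessel
Reagents that add atoms: 2-methyl-2-butene, CC=C(C)C
Why: Olefin cross-metathesis converts only the monosubstituted terminal alkene into the prenyl terminus because the two trisubstituted alkenes do not engage the ruthenium carbene, and the stereocentre is untouched.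

**Step 4**
Reactants: 8 (8R)-8-hydroxyfarnesyl acetate; 9 acryloyl chloride
Product: 10 (2E,6E,8R)-8-(acryloyloxy)-3,7,11-trimethyldodeca-2,6,10-trien-1-yl acetate
Conditions: 9 (1.5 equiv), Et3N (2.5 equiv), DMAP (5 mol %), CH2Cl2, −20 → 0 °C
Reagents that add atoms: acryloyl chloride, C=CC(Cl)=O
Why: DMAP-catalysed O-acylation of the only free hydroxyl proceeds with retention at C8 and installs an ester that is both the cation-compatible C8 substituent for the cyclisation and the handle for the final metathesis.

**Step 5**
Reactants: 10 (2E,6E,8R)-8-(acryloyloxy)-3,7,11-trimethyldodeca-2,6,10-trien-1-yl acetate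
Product: 11 (2E,6E,8R)-8-(acryloyloxy)-3,7,11-trimethyldodeca-2,6,10-trien-1-ol [(8R)-8-acryloyloxyfarnesol]
Conditions: Candida antarctica lipase B (immobilised, Novozym 435), n-BuOH (5 equiv), MTBE, 35 °C
Reagents that add atoms: none
Why: Lipase-catalysed transesterification (acyl-enzyme mechanism) removes the unhindered primary acetate under neutral conditions, whereas the secondary acrylate flanked by two large groups does not fit the active site and no alkoxide is present to add to the acrylate.

**Step 6**
Reactants: 11 (8R)-8-acryloyloxyfarnesol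
Product: 12 1β-acryloyloxydrimenol [(1R,5S,9S,10S)-1-acryloyloxydrim-7-en-11-ol]
Conditions: FSO3H (8 equiv), 2-nitropropane, −78 °C, 0.02 M, 20 min; Et3N quench at −78 °C, then aq. NaHCO3
Reagents that add atoms: none
Why: Proposed new method: a Brønsted-superacid cation–olefin bicyclisation of the Stork–Eschenmoser type (closest known case: FSO3H conversion of (E,E)-farnesol into drimenol) is applied to a substrate carrying an allylic acyloxy stereocentre, in which protonation occurs at the ester-remote, most electron-rich C10=C11 alkene, the tertiary cation closes ring A (C11–C6 bond) and then ring B (C7–C2 bond) through the chair–chair anti-addition array of the two E alkenes (trans ring fusion, 9β-CH2OH), the C8 acryloyloxy group takes the equatorial site of the ring A chair where its C–O bond lies in the nodal plane of the reacting π bond and the axial C8–H bond can stabilise the developing C7 cation, so that the 8R centre (future C1) should fix C5, C9 and C10 in the required sense, and loss of H-7 gives the trisubstituted Δ7 alkene while the electron-poor acryloyl C=C is no cation trap.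

**Step 7**
Reactants: 12 1β-acryloyloxydrimenol
Product: 13 (1R,5S,9S,10S)-1-acryloyloxydrim-7-ene-11,12-diol
Conditions: SeO2 (0.3 equiv), t-BuOOH (5.5 M in decane, 2.5 equiv), salicylic acid (0.1 equiv), CH2Cl2, 0 °C → rt
Reagents that add atoms: tert-butyl hydroperoxide, CC(C)(C)OO (oxygen source); selenium dioxide, O=[Se]=O (catalytic oxygen carrier)
Why: Catalytic Riley allylic hydroxylation (ene/[2,3] sequence) attacks the methyl on the more substituted alkene carbon C8 in preference to the C9 methine (CH3 > CH rule), and re-oxidation of selenium by t-BuOOH keeps the reaction mainly at the alcohol stage without touching any stereocentre.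

**Step 8**
Reactants: 13 (1R,5S,9S,10S)-1-acryloyloxydrim-7-ene-11,12-diol
Product: 15 1β-acryloyloxypolygodial [(1R,5S,9R,10S)-1-acryloyloxydrim-7-ene-11,12-dial], via bis(alkoxysulfonium) dichloride 14 (not isolated)
Conditions: (COCl)2 (3 equiv), DMSO (6 equiv), CH2Cl2, −78 °C; add 13; then Et3N (8 equiv), −78 → −40 °C; pH 7 buffer quench
Reagents that add atoms: none
Why: In the Swern oxidation both hydroxyls are converted into alkoxysulfonium ions before base is added, so the two aldehydes are released together (no lactol or lactone), and the low temperature keeps the epimerisable 9β-CHO centre intact.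

**Step 9**
Reactants: 15 1β-acryloyloxypolygodial; 16 4-vinylphenol
Product: 17 (1R,5S,9R,10S)-1-[(E)-3-(4-hydroxyphenyl)prop-2-enoyloxy]drim-7-ene-11,12-dial (target, CNP0187624.1)
Conditions: 16 (3 equiv, fresh), second-generation Hoveyda–Grubbs catalyst RuCl2(H2IMes)(=CH-C6H4-2-O-i-Pr) (5 mol %), CH2Cl2, 40 °C, 6 h
Reagents that add atoms: 4-vinylphenol, C=Cc1ccc(O)cc1
Why: Acrylate–styrene olefin cross-metathesis gives the conjugated E-cinnamate under base-free neutral conditions, so the free phenol, the dialdehyde and C9 survive, and the trisubstituted enal alkene is inert to the catalyst.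

**Compound list**
1 | geranyl acetate, (2E)-3,7-dimethylocta-2,6-dien-1-yl acetate | CC(C)=CCC/C(C)=C/COC(C)=O | starting material
2 | (2E,6E)-8-hydroxy-3,7-dimethylocta-2,6-dien-1-yl acetate | OC/C(C)=C/CC/C(C)=C/COC(C)=O | intermediate (not isolated)
3 | (2E,6E)-3,7-dimethyl-8-oxoocta-2,6-dien-1-yl acetate | O=C/C(C)=C/CC/C(C)=C/COC(C)=O | intermediate
4 | B-allyldiisopinocampheylborane of the (−)-α-pinene series, allylbis[(1S,2R,3S,5S)-2,6,6-trimethylbicyclo[3.1.1]hept-3-yl]borane | C=CCB([C@H]1C[C@H]2C[C@@H]([C@@H]1C)C2(C)C)[C@H]1C[C@H]2C[C@@H]([C@@H]1C)C2(C)C | starting material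
5 | diisopinocampheylborinate ester of 6 (8R) | C=CC[C@@H](OB([C@H]1C[C@H]2C[C@@H]([C@@H]1C)C2(C)C)[C@H]1C[C@H]2C[C@@H]([C@@H]1C)C2(C)C)/C(C)=C/CC/C(C)=C/COC(C)=O | intermediate (not isolated)
6 | (2E,6E,8R)-8-hydroxy-3,7-dimethylundeca-2,6,10-trien-1-yl acetate | C=CC[C@@H](O)/C(C)=C/CC/C(C)=C/COC(C)=O | intermediate
7 | 2-methyl-2-butene | CC=C(C)C | starting material
8 | (2E,6E,8R)-8-hydroxy-3,7,11-trimethyldodeca-2,6,10-trien-1-yl acetate | CC(C)=CC[C@@H](O)/C(C)=C/CC/C(C)=C/COC(C)=O | intermediate
9 | acryloyl chloride | C=CC(Cl)=O | starting material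
10 | (2E,6E,8R)-8-(acryloyloxy)-3,7,11-trimethyldodeca-2,6,10-trien-1-yl acetate | CC(C)=CC[C@@H](OC(=O)C=C)/C(C)=C/CC/C(C)=C/COC(C)=O | intermediate
11 | (2E,6E,8R)-8-(acryloyloxy)-3,7,11-trimethyldodeca-2,6,10-trien-1-ol | CC(C)=CC[C@@H](OC(=O)C=C)/C(C)=C/CC/C(C)=C/CO | intermediate
12 | 1β-acryloyloxydrimenol, (1R,5S,9S,10S)-1-acryloyloxydrim-7-en-11-ol; trans-decalin, 10β-CH3, 5α-H, 9β-CH2OH, 1β-ester | CC1(C)CC[C@@H](OC(=O)C=C)[C@]2(C)[C@@H](CO)C(C)=CC[C@@H]12 | intermediate
13 | (1R,5S,9S,10S)-1-acryloyloxydrim-7-ene-11,12-diol | CC1(C)CC[C@@H](OC(=O)C=C)[C@]2(C)[C@@H](CO)C(CO)=CC[C@@H]12 | intermediate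
14 | 11,12-bis(dimethylsulfonio-oxy) derivative of 13, dichloride | CC1(C)CC[C@@H](OC(=O)C=C)[C@]2(C)[C@@H](CO[S+](C)C)C(CO[S+](C)C)=CC[C@@H]12.[Cl-].[Cl-] | intermediate (not isolated)
15 | 1β-acryloyloxypolygodial, (1R,5S,9R,10S)-1-acryloyloxydrim-7-ene-11,12-dial; 9β-CHO | CC1(C)CC[C@@H](OC(=O)C=C)[C@]2(C)[C@@H](C=O)C(C=O)=CC[C@@H]12 | intermediate
16 | 4-vinylphenol (4-hydroxystyrene) | C=Cc1ccc(O)cc1 | starting material
17 | 1β-[(E)-p-coumaroyloxy]polygodial, (1R,5S,9R,10S)-1-[(E)-3-(4-hydroxyphenyl)prop-2-enoyloxy]drim-7-ene-11,12-dial | CC1(C)CC[C@@H](OC(=O)/C=C/c2ccc(O)cc2)[C@]2(C)[C@@H](C=O)C(C=O)=CC[C@@H]12 | target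

**Step count**
Total steps: 9. Longest linear sequence: 9 (1 → 17); all other partners (4, 7, 9, 16) are purchased.

**Steps most likely to fail**

Step 6 (bicyclisation). The acyloxy group next to the C7 cation may stall the cascade after ring A, the cyclisation may take the other alkene face, or the exocyclic or tetrasubstituted alkene isomers may form. The fallback sets out from 11 and comes back at 12. It replaces protonation by soft-metal π-activation under non-acidic conditions, in which the esters stay unprotonated and the terminal alkene is selected more cleanly. The Hg(OTf)2·PhNMe2 complex (1.2 equiv, MeNO2, −20 °C) adds divalent mercury to C10=C11 and triggers the same chair–chair closure of ring A, then ring B. Aqueous NaCl then gives 3β-chloromercurio-1β-acryloyloxydrimenol F1. Reductive demercuration (NaBH4, THF/EtOH, −20 °C, short contact time to spare the acrylate) returns 12.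

Step 7 (allylic hydroxylation). The free diol may over-oxidise to the 12-aldehyde (which closes to a lactol), or conversion may be poor. The fallback sets out from 12 and comes back at 13 by a redox detour. The Riley oxidation is pushed on purpose to the aldehyde level with stoichiometric SeO2 (1,4-dioxane, 80 °C), and 1β-acryloyloxy-11-hydroxydrim-7-en-12-al F2 is isolated (it equilibrates with its cyclic hemiacetal). A Luche 1,2-reduction (NaBH4, CeCl3·7H2O, MeOH, −40 °C) then gives 13 without touching the acrylate.

Step 9 (final cross-metathesis). 4-Vinylphenol may polymerise or homodimerise, or the catalyst may die on the dialdehyde. The fallback sets out from 15 and comes back at 17 by changing the bond-forming reaction to a Heck–Matsuda arylation. 4-Hydroxybenzenediazonium tetrafluoroborate F3 (from 4-aminophenol, NaNO2, HBF4) is coupled with the acrylate using Pd(OAc)2 (5 mol %), NaOAc (1.1 equiv, acid buffer), MeCN, 25 °C. The aryl–palladium species adds to the acrylate terminus and syn β-hydride elimination gives the E-cinnamate directly, again without phenol protection.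

**Further compounds**
F1 | step 6 | 3β-chloromercurio-1β-acryloyloxydrimenol | CC1(C)[C@@H]([Hg]Cl)C[C@@H](OC(=O)C=C)[C@]2(C)[C@@H](CO)C(C)=CC[C@@H]12
F2 | step 7 | 1β-acryloyloxy-11-hydroxydrim-7-en-12-al | CC1(C)CC[C@@H](OC(=O)C=C)[C@]2(C)[C@@H](CO)C(C=O)=CC[C@@H]12
F3 | step 9 | 4-hydroxybenzenediazonium tetrafluoroborate | Oc1ccc([N+]#N)cc1.F[B-](F)(F)F
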